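**Strategy.** Everything rests on disconnecting the O1–C2 bond of the dihydropyran ring. Quaternary C2 carries both the ring oxygen and the C1'=C2' alkene of the side-chain diene, so it is a tertiary allylic aryl ether: the retron of a Wacker-type oxidative cyclization. In one operation an enantioselective oxypalladation adds the phenol oxygen to C2 of a trisubstituted alkene, and β-hydride elimination of the doubly allylic C2'–H then unveils the conjugated (1'E,3'E)-diene, so ring, stereocentre and diene arise together. The precursor is an achiral open-chain phenol bearing a skipped (1,4-) diene, assembled from two terminal alkynes by zirconium-catalysed carboalumination and palladium-catalysed alkenyl–allyl coupling.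

Key step: step 7

Locants: chromane numbering (O1, C2, C3, C4) for the pyran ring; C1' to C6' for the side chain, counted from C2.

Assumption: the sense of induction of the BOXAX ligand is taken by analogy with the formation of 2-methyl-2-vinylchromanes, so (R,R)-Bn-BOXAX (2,2'-bis[(4R)-4-benzyl-4,5-dihydrooxazol-2-yl]-1,1'-binaphthyl, (R) axis) is written for the (R)-product. If the sense proved opposite, the (S,S)-ligand would be used.

Step 1
Reactants: 1 methyl 4-hydroxy-3-iodobenzoate; 2 allyl alcohol
Product: 4 methyl 2-hydroxy-3,4-dihydro-2H-chromene-6-carboxylate (racemic lactol), via hydroxy aldehyde 3 (not isolated)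
Conditions: Pd(OAc)2 (3 mol%), NaHCO3, n-Bu4NCl, DMF, 45 °C
Reagents that add atoms: none
Why: Mizoroki–Heck arylation of allyl alcohol under Jeffery conditions places the aryl group on the terminal carbon, β-hydride elimination toward the carbinol gives the enol and hence aldehyde 3, which closes to lactol 4, and the phenol and ester are inert to NaHCO3.

Step 2
Reactants: 4 methyl 2-hydroxy-3,4-dihydro-2H-chromene-6-carboxylate
Product: 5 methyl 3-(but-3-yn-1-yl)-4-hydroxybenzoate
Conditions: Ohira–Bestmann reagent (1.5 equiv), K2CO3 (3 equiv), MeOH, 0 °C to rt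
Reagents that add atoms: Ohira–Bestmann reagent, dimethyl (1-diazo-2-oxopropyl)phosphonate, COP(=O)(OC)C(=[N+]=[N-])C(C)=O
Why: Seyferth–Gilbert homologation in the Ohira–Bestmann form: in K2CO3/MeOH lactol 4 stands in ring–chain equilibrium with its open phenoxide aldehyde form (the tautomer numbered 3 in step 1), which condenses with the diazomethylphosphonate anion generated in the flask and, after loss of N2 and a 1,2-hydrogen shift, should give the terminal alkyne without touching the methyl ester.

Step 3
Reactants: 6 dihydro-β-ionone (4-(2,6,6-trimethylcyclohex-1-en-1-yl)butan-2-one)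
Product: 8 2-(but-3-yn-1-yl)-1,3,3-trimethylcyclohex-1-ene, via enol phosphate 7 (not isolated)
Conditions: LiN(i-Pr)2 (1.1 equiv), THF, −78 °C; ClP(O)(OEt)2, −78 °C to rt; then LiN(i-Pr)2 (2.3 equiv), −78 °C to rt; H2O
Reagents that add atoms: none
Why: Negishi conversion of a methyl ketone into a terminal alkyne: kinetic deprotonation at the methyl group, O-phosphorylation to enol phosphate 7 and amide-induced β-elimination, with the product stored as its lithium acetylide until work-up.

Step 4
Reactants: 8 2-(but-3-yn-1-yl)-1,3,3-trimethylcyclohex-1-ene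
Product: 10 (2E)-3-methyl-5-(2,6,6-trimethylcyclohex-1-en-1-yl)pent-2-en-1-ol, via alkenylalane 9 (not isolated)
Conditions: AlMe3 (2 equiv), Cp2ZrCl2 (0.25 equiv), CH2Cl2, 0 °C to rt; volatiles removed; n-BuLi, THF/hexane, −78 °C; (CH2O)n, −78 °C to rt; cold 1 M HCl
Reagents that add atoms: trimethylaluminium, C[Al](C)C; paraformaldehyde (as formaldehyde), C=O
Why: Negishi zirconium-catalysed carboalumination adds methyl and aluminium syn across the terminal alkyne with aluminium on the terminal carbon, which fixes the (E)-trisubstituted alkene, and the alanate formed with n-BuLi is hydroxymethylated by formaldehyde with retention while the tetrasubstituted ring alkene stays inert.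

Step 5
Reactants: 10 (2E)-3-methyl-5-(2,6,6-trimethylcyclohex-1-en-1-yl)pent-2-en-1-ol
Product: 11 2-[(3E)-5-chloro-3-methylpent-3-en-1-yl]-1,3,3-trimethylcyclohex-1-ene
Conditions: PPh3 (1.3 equiv), CCl4, reflux
Reagents that add atoms: tetrachloromethane, ClC(Cl)(Cl)Cl
Why: Appel chlorination: chloride displaces the alkoxyphosphonium group at the primary allylic carbon in an SN2 reaction, which should proceed without allylic transposition or loss of alkene geometry.

Step 6
Reactants: 5 methyl 3-(but-3-yn-1-yl)-4-hydroxybenzoate; 11 2-[(3E)-5-chloro-3-methylpent-3-en-1-yl]-1,3,3-trimethylcyclohex-1-ene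
Product: 13 methyl 4-hydroxy-3-[(3E,6E)-3,7-dimethyl-9-(2,6,6-trimethylcyclohex-1-en-1-yl)nona-3,6-dien-1-yl]benzoate, via alkenylalane 12 (not isolated)
Conditions: 5, AlMe3 (3.5 equiv), Cp2ZrCl2 (0.3 equiv), CH2Cl2, 0 °C to rt; volatiles removed; then 11, Pd(PPh3)4 (5 mol%), THF, rt; cold dilute HCl
Reagents that add atoms: trimethylaluminium, C[Al](C)C
Why: A second Negishi carboalumination (the phenol is masked in the flask as its dimethylaluminium phenoxide and the electron-rich benzoate should resist AlMe3 at or below room temperature) is followed by Negishi palladium-catalysed alkenyl–allyl cross-coupling, which joins 12 to the primary terminus of the π-allyl unit from 11 with retention of both alkene geometries to give the 1,4-diene.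

Step 7
Reactants: 13 methyl 4-hydroxy-3-[(3E,6E)-3,7-dimethyl-9-(2,6,6-trimethylcyclohex-1-en-1-yl)nona-3,6-dien-1-yl]benzoate
Product: 14 methyl (2R)-2-methyl-2-[(1E,3E)-4-methyl-6-(2,6,6-trimethylcyclohex-1-en-1-yl)hexa-1,3-dien-1-yl]-3,4-dihydro-2H-chromene-6-carboxylate
Conditions: Pd(OCOCF3)2 (10 mol%), (R,R)-Bn-BOXAX (20 mol%), p-benzoquinone (4 equiv), MeOH, rt to 60 °C
Reagents that add atoms: none
Why: The Pd(OCOCF3)2–BOXAX complex binds the trisubstituted alkene that becomes C2=C1', the phenol oxygen adds to its methyl-bearing carbon (oxypalladation, forming O1–C2 and a C1'–Pd bond), and β-hydride elimination, possible only toward the doubly allylic C2'–H because C2 is quaternary, releases the (1'E,3'E)-diene while p-benzoquinone returns the palladium hydride to divalent palladium. The closest known reaction type is the enantioselective Wacker-type oxidative cyclization of 2-(alkenyl)phenols with trisubstituted alkenes to 2-methyl-2-vinylchromanes under BOXAX ligands. The dihydropyran ring closes in the 6-exo-trig mode. The C2 stereocentre is set by the ligand, which selects the alkene enantioface attacked by oxygen, and the C1' centre formed in passing is erased by the elimination. The step needs chemoselectivity among three alkenes, Markovnikov regioselectivity and (E)-selective elimination: only the proximal alkene reaches oxygen through a six-membered transition state, the tetrasubstituted ring alkene does not bind palladium, attack at the more substituted carbon avoids a seven-membered ring, and the trans alkene follows from the syn-elimination conformer that keeps C2 and the C3' alkenyl group apart.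

Step 8
Reactants: 14 methyl (2R)-2-methyl-2-[(1E,3E)-4-methyl-6-(2,6,6-trimethylcyclohex-1-en-1-yl)hexa-1,3-dien-1-yl]-3,4-dihydro-2H-chromene-6-carboxylate
Product: 15 (2R)-2-methyl-2-[(1E,3E)-4-methyl-6-(2,6,6-trimethylcyclohex-1-en-1-yl)hexa-1,3-dien-1-yl]-3,4-dihydro-2H-chromene-6-carboxylic acid
Conditions: LiOH·H2O (5 equiv), THF/MeOH/H2O, 40 °C; then 1 M HCl to pH 4–5, 0 °C
Reagents that add atoms: lithium hydroxide (hydroxide oxygen of the acid), [Li+].[OH-]
Why: Saponification of the methyl benzoate by acyl–oxygen cleavage leaves the base-stable tertiary allylic aryl ether and the diene untouched, and the mild cold acidification avoids ionising the C2–O bond, so the stereocentre should be kept.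

**Compound list**
1 | methyl 4-hydroxy-3-iodobenzoate | COC(=O)c1ccc(O)c(I)c1 | starting material
2 | allyl alcohol (prop-2-en-1-ol) | C=CCO | starting material
3 | methyl 4-hydroxy-3-(3-oxopropyl)benzoate (open hydroxy aldehyde) | COC(=O)c1ccc(O)c(CCC=O)c1 | intermediate
4 | methyl 2-hydroxy-3,4-dihydro-2H-chromene-6-carboxylate (racemic lactol, ring-chain tautomer of 3) | COC(=O)c1ccc2OC(O)CCc2c1 | intermediate
5 | methyl 3-(but-3-yn-1-yl)-4-hydroxybenzoate | COC(=O)c1ccc(O)c(CCC#C)c1 | intermediate
6 | dihydro-β-ionone, 4-(2,6,6-trimethylcyclohex-1-en-1-yl)butan-2-one | CC(=O)CCC1=C(C)CCCC1(C)C | starting material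
7 | diethyl 4-(2,6,6-trimethylcyclohex-1-en-1-yl)but-1-en-2-yl phosphate | C=C(CCC1=C(C)CCCC1(C)C)OP(=O)(OCC)OCC | intermediate
8 | 2-(but-3-yn-1-yl)-1,3,3-trimethylcyclohex-1-ene | C#CCCC1=C(C)CCCC1(C)C | intermediate
9 | dimethyl[(1E)-2-methyl-4-(2,6,6-trimethylcyclohex-1-en-1-yl)but-1-en-1-yl]alumane | C[Al](C)/C=C(\C)CCC1=C(C)CCCC1(C)C | intermediate
10 | (2E)-3-methyl-5-(2,6,6-trimethylcyclohex-1-en-1-yl)pent-2-en-1-ol | OC/C=C(\C)CCC1=C(C)CCCC1(C)C | intermediate
11 | 2-[(3E)-5-chloro-3-methylpent-3-en-1-yl]-1,3,3-trimethylcyclohex-1-ene | ClC/C=C(\C)CCC1=C(C)CCCC1(C)C | intermediate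
12 | methyl 4-[(dimethylalumanyl)oxy]-3-[(3E)-4-(dimethylalumanyl)-3-methylbut-3-en-1-yl]benzoate | COC(=O)c1ccc(O[Al](C)C)c(CC/C(C)=C/[Al](C)C)c1 | intermediate
13 | methyl 4-hydroxy-3-[(3E,6E)-3,7-dimethyl-9-(2,6,6-trimethylcyclohex-1-en-1-yl)nona-3,6-dien-1-yl]benzoate | COC(=O)c1ccc(O)c(CC/C(C)=C/C/C=C(\C)CCC2=C(C)CCCC2(C)C)c1 | intermediate
14 | methyl (2R)-2-methyl-2-[(1E,3E)-4-methyl-6-(2,6,6-trimethylcyclohex-1-en-1-yl)hexa-1,3-dien-1-yl]-3,4-dihydro-2H-chromene-6-carboxylate | CC1=C(CC/C(C)=C/C=C/[C@@]2(C)CCc3cc(C(=O)OC)ccc3O2)C(C)(C)CCC1 | intermediate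
15 | (2R)-2-methyl-2-[(1E,3E)-4-methyl-6-(2,6,6-trimethylcyclohex-1-en-1-yl)hexa-1,3-dien-1-yl]-3,4-dihydro-2H-chromene-6-carboxylic acid | CC1=C(CC/C(C)=C/C=C/[C@@]2(C)CCc3cc(C(=O)O)ccc3O2)C(C)(C)CCC1 | target

**Step count.** Total: 8 steps. Longest linear sequence: 6 steps (6 → 8 → 10 → 11 → 13 → 14 → 15).

**Steps most likely to fail**

Step 7. The enantioselectivity may be eroded if palladium is chelated by the skipped diene. The palladium hydride may also re-add to the product diene and isomerise it, or benzoquinone may slowly capture the diene in a Diels–Alder reaction. The fallback closes the same O1–C2 bond by asymmetric allylic etherification with zerovalent palladium and adds the diene afterwards. It sets out from 5 (and from alkenylalane 9 of step 4) and returns at 14. Carboalumination of 5 (AlMe3, Cp2ZrCl2), then n-BuLi at −78 °C and paraformaldehyde, would give methyl 4-hydroxy-3-[(3E)-5-hydroxy-3-methylpent-3-en-1-yl]benzoate F1. Methyl chloroformate and pyridine would convert it into the bis(methyl carbonate) F2, and pyrrolidine at 0 °C should cleave only the aryl carbonate to give the phenol allyl carbonate F3. Tsuji–Trost cyclization (Pd2(dba)3·CHCl3, the DACH-phenyl Trost ligand in the enantiomeric form that delivers (R), AcOH, CH2Cl2) would give methyl (2R)-2-ethenyl-2-methylchromane-6-carboxylate F4. Iodinolysis of 9 (I2, THF, −30 °C) would give 2-[(3E)-4-iodo-3-methylbut-3-en-1-yl]-1,3,3-trimethylcyclohex-1-ene F5. A Heck coupling of F5 with the vinyl group of F4 (Pd(OAc)2, Ag2CO3, DMF) would then build the (1'E,3'E)-diene, since elimination is possible only away from quaternary C2, and arrive at 14.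

Step 6. AlMe3 may transfer a methyl group to the benzoate, the aluminium phenoxide may slow the carboalumination by aggregation, or the phenoxide may be O-allylated by the π-allyl palladium species. The fallback forms the aryl–CH2 bond last, so that phenol and ester never meet AlMe3. It sets out from 11 and 1 and returns at 13. Carboalumination of but-1-en-3-yne (AlMe3, Cp2ZrCl2) would give dimethyl[(1E)-2-methylbuta-1,3-dien-1-yl]alumane F6. Its Pd(PPh3)4-catalysed coupling with 11 would give the tetraene 2-[(3E,6E)-3,7-dimethylnona-3,6,8-trien-1-yl]-1,3,3-trimethylcyclohex-1-ene F7. Hydroboration of the terminal vinyl group alone with 9-BBN-H would give the B-alkyl-9-borabicyclo[3.3.1]nonane F8. A B-alkyl Suzuki–Miyaura coupling of F8 with iodophenol 1 (PdCl2(dppf), K3PO4, DMF/H2O) would give 13.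

Step 2. Ring opening of lactol 4 may be incomplete so that the homologation stalls, or the enolisable aldehyde may be consumed by base-induced self-condensation. The fallback attaches the butynyl chain by cross-coupling and bypasses the lactol. It sets out from 1 and returns at 5. Acetylation (Ac2O, pyridine) would give methyl 4-acetoxy-3-iodobenzoate F9. Commercial (4-bromobut-1-yn-1-yl)trimethylsilane with zinc dust and LiCl in THF would give [4-(trimethylsilyl)but-3-yn-1-yl]zinc bromide F10. Negishi coupling of F9 with F10 (Pd(OAc)2, SPhos, THF) would give methyl 4-acetoxy-3-[4-(trimethylsilyl)but-3-yn-1-yl]benzoate F11. K2CO3 in MeOH would then remove the acetate and the C-silyl group together to give 5.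

**Further compounds**
F1 | step 7 | methyl 4-hydroxy-3-[(3E)-5-hydroxy-3-methylpent-3-en-1-yl]benzoate | COC(=O)c1ccc(O)c(CC/C(C)=C/CO)c1
F2 | step 7 | methyl 4-[(methoxycarbonyl)oxy]-3-{(3E)-5-[(methoxycarbonyl)oxy]-3-methylpent-3-en-1-yl}benzoate | COC(=O)Oc1ccc(C(=O)OC)cc1CC/C(C)=C/COC(=O)OC
F3 | step 7 | methyl 4-hydroxy-3-{(3E)-5-[(methoxycarbonyl)oxy]-3-methylpent-3-en-1-yl}benzoate | COC(=O)OC/C=C(\C)CCc1cc(C(=O)OC)ccc1O
F4 | step 7 | methyl (2R)-2-ethenyl-2-methylchromane-6-carboxylate | C=C[C@@]1(C)CCc2cc(C(=O)OC)ccc2O1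
F5 | step 7 | 2-[(3E)-4-iodo-3-methylbut-3-en-1-yl]-1,3,3-trimethylcyclohex-1-ene | I/C=C(\C)CCC1=C(C)CCCC1(C)C
F6 | step 6 | dimethyl[(1E)-2-methylbuta-1,3-dien-1-yl]alumane | C[Al](C)/C=C(\C)C=C
F7 | step 6 | 2-[(3E,6E)-3,7-dimethylnona-3,6,8-trien-1-yl]-1,3,3-trimethylcyclohex-1-ene | C=C/C(C)=C/C/C=C(\C)CCC1=C(C)CCCC1(C)C
F8 | step 6 | 9-[(3E,6E)-3,7-dimethyl-9-(2,6,6-trimethylcyclohex-1-en-1-yl)nona-3,6-dien-1-yl]-9-borabicyclo[3.3.1]nonane | B1(CC/C(C)=C/C/C=C(\C)CCC2=C(C)CCCC2(C)C)C3CCCC1CCC3
F9 | step 2 | methyl 4-acetoxy-3-iodobenzoate | COC(=O)c1ccc(OC(C)=O)c(I)c1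
F10 | step 2 | [4-(trimethylsilyl)but-3-yn-1-yl]zinc bromide | C[Si](C)(C)C#CCC[Zn]Br
F11 | step 2 | methyl 4-acetoxy-3-[4-(trimethylsilyl)but-3-yn-1-yl]benzoate | COC(=O)c1ccc(OC(C)=O)c(CCC#C[Si](C)(C)C)c1
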